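The vessel is closed and stirred, so I treated it as a tank whose starting material drains into product, and I began with the pace at which it opens.

the same everywhere: starting material 1.1 M

| charge | reagent | initiator | temperature | remark | time |
|---|---|---|---|---|---|
| grey | 1 equiv | 1 mol% | 5 °C | run made earlier |  |
| winter | 1.50 equiv | 1.5 mol% |  | at 35 °C throughout | 15 h |
| midnight | 1.50 equiv | 1 mol% |  | at 5 °C until 5.0 h, from then on at 35 °C | 15 h |

- grey (time / h: product / %): 0.667: 7; 1.33: 12; 2.00: 14; 2.50: 17; 3.00: 17

(each reading ± 1.5 percentage points)

- percentages count the starting material that a species holds: one ended chains B counts as two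
- reactions considered so far: initiator -> 2 initiating radical; starting material + initiating radical -> chain carrier; reagent + chain carrier -> product + initiating radical; 2 initiating radical -> ended chains A; 2 chain carrier -> ended chains B; reagent <-> dormant form
- the earlier runs do not show what temperature does; that part of a forecast is a guess
- no earlier run changes the charge of initiator; that part of a forecast is a guess

- the winner by amount of product, in percent of the starting material charged; "neither" if no more than 2 percentage points parts them (winter / midnight / neither)
- how much product is there at the end, in percent of the starting material charged: winter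
- how much product is there at the end, in percent of the starting material charged: midnight

The first grey reading, 7% at 0.667 h, gave 9.53 h as the fill time: the time in which the opening pace would convert the whole charge. It carries the scatter of that reading. Both new flasks hold 1.50 equiv of reagent, so the reagent charge covers the starting material. If the rate falls in step with [starting material], a pseudo-first-order picture, the integral is an exponential, and my reckoning at the temperature of the grey run gave 79.3% of product at 15 h. But the same curve gave 27.0% at 3.00 h, more than the 17% read in the grey run, so I held that figure loosely. Putting winter first was my guess, since no earlier run shows what temperature or the charge of initiator does.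

The forecast, which took as the likeliest cause of the stall in the grey run that “the initiator is used up at roughly 0.7 per hour”, gave 20% for winter and 28% for midnight, with midnight ahead. These figures differ from mine.

The simulation gave 94.4% for winter and 89.1% for midnight, so winter won.

    initiator → 2 initiating radical (k = 1.90 × 10⁻⁵ s⁻¹, Ea = 87.0 kJ mol⁻¹)
    starting material + initiating radical → chain carrier (k = 2200 M⁻¹ s⁻¹, Ea = 37.0 kJ mol⁻¹)
    reagent + chain carrier → product + initiating radical (k = 1500 M⁻¹ s⁻¹, Ea = 37.0 kJ mol⁻¹)
    2 initiating radical → ended chains A (k = 3.70 × 10⁶ M⁻¹ s⁻¹, Ea = 11.0 kJ mol⁻¹)
    2 chain carrier → ended chains B (k = 9.40 × 10⁸ M⁻¹ s⁻¹, Ea = 9.00 kJ mol⁻¹)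
    reagent ⇌ dormant form (K = 0.940, k = 4.40 × 10⁻⁵ s⁻¹, Ea = 80.0 kJ mol⁻¹, ΔH = 0 kJ mol⁻¹)
    (constants at 5 °C)

At midnight's change of temperature, 5.00 h, the fill curve gave 40.8% and the flask held 36.0%. At 7.50 h the curve gave 54.5%, while winter held 94.4%, more than the cold curve. At 15.0 h initiator stood at 0% in winter and 0% in midnight. Ten times the time changes the product of neither flask, so in that respect both had come to rest: at 150 h winter stays at 94.4% and midnight at 89.1%, with 8.91% of its starting material unconverted.

Readings and results are simulated on assumed constants, noise included.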